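**Retrosynthetic overview**

1. Target 24 comes from macrocycle 23 by one unmasking step (allylic MOM ether and 1,3-dioxolane).
2. Feature used: in ring B (the 2-hydroxybenzaldehyde arene; C1 = CHO carbon, C2 = OH, C6 = alkenyl) the free OH on C2 is para to C5, the carbon bearing the diaryl ether oxygen. The C5–O bond is a ring bond of the 12-membered macrocycle, so the ether carbon can start as the para C–H of a phenol.
3. Key disconnection: ring B C5–O(ring A) gives open bis-phenol ester 20. Oxidation of the ring B phenol with PhI(OAc)2 and capture by the ring A phenol oxygen closes the macrocycle.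
4. 20 comes from alkynol 11 by Steglich esterification (acid 14), Sonogashira coupling (bromide 17) and Lindlar reduction. 11 comes from hexanal by syn-selective asymmetric alkoxyallylboration (both stereocentres), then vinyl to ethynyl.
5. Ring order: both arenes are bought; the 12-membered ring is the only ring formed, in step 12.

Key step: step 12

Remark: 3-(methoxymethoxy)prop-1-ene (2) is assumed to be purchasable; it is otherwise one step from allyl alcohol and chloromethyl methyl ether.

Remark: the spectator groups through the ring closure are a MOM ether on the allylic oxygen (it arrives with the allylboration reagent and leaves only the pentyl carbinol free for acylation) and a 1,3-dioxolane on the aldehyde (more robust beside a free phenol than an open-chain acetal). Ring A numbering: C1 = ester carbon, C2 = methyl, C5 = OH.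

**Route**

Step 1
Reactants: 1 hexanal; 2 3-(methoxymethoxy)prop-1-ene
Product: 6 (3S,4S)-3-(methoxymethoxy)non-1-en-4-ol, via (Z)-3-(methoxymethoxy)allyllithium 3 (not isolated), via (Z)-γ-alkoxyallyl diisopinocampheylborane 4 (not isolated), via borinate adduct 5 (not isolated)
Conditions: 2, s-BuLi, THF, −78 °C; (+)-B-methoxydiisopinocampheylborane [from (−)-α-pinene]; BF3·OEt2, then 1, −78 °C; NaOH, H2O2, 0 °C to rt
Reagents that add atoms: none
Why: Brown-type asymmetric alkoxyallylboration, in which the chelated Z allyllithium keeps its geometry on transfer to boron, the allylborane adds through a closed six-membered chair (Zimmerman–Traxler type) that turns the Z geometry into the 3,4-syn relation, and the isopinocampheyl groups from (−)-α-pinene direct the allyl unit to the Re face of hexanal, which sets 4S and, through the chair, 3S.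

Step 2
Reactants: 6 (3S,4S)-3-(methoxymethoxy)non-1-en-4-ol
Product: 7 tert-butyl{[(3S,4S)-3-(methoxymethoxy)non-1-en-4-yl]oxy}dimethylsilane
Conditions: TBSCl, imidazole, DMF, rt
Reagents that add atoms: tert-butyldimethylsilyl chloride (TBSCl), CC(C)(C)[Si](C)(C)Cl
Why: Standard silyl ether formation at the only hydroxyl, needed so that the β-oxygen is not free when the aldehyde is made and homologated under basic conditions.

Step 3
Reactants: 7 tert-butyl{[(3S,4S)-3-(methoxymethoxy)non-1-en-4-yl]oxy}dimethylsilane
Product: 9 (2R,3S)-3-[(tert-butyldimethylsilyl)oxy]-2-(methoxymethoxy)octanal, via secondary ozonide 8 (not isolated)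
Conditions: O3, CH2Cl2, −78 °C; then PPh3, −78 °C to rt
Reagents that add atoms: ozone, [O-][O+]=O
Why: Ozonolysis with reductive work-up cleaves the terminal alkene to the aldehyde, the secondary ozonide being reduced by the phosphine, without touching the ethers or the two stereocentres.

Step 4
Reactants: 9 (2R,3S)-3-[(tert-butyldimethylsilyl)oxy]-2-(methoxymethoxy)octanal
Product: 10 tert-butyl{[(3S,4S)-3-(methoxymethoxy)non-1-yn-4-yl]oxy}dimethylsilane
Conditions: dimethyl (1-diazo-2-oxopropyl)phosphonate, K2CO3, MeOH, 0 °C to rt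
Reagents that add atoms: dimethyl (1-diazo-2-oxopropyl)phosphonate, CC(=O)C(=[N+]=[N-])P(=O)(OC)OC
Why: Ohira–Bestmann (Seyferth–Gilbert) homologation, in which methanolysis of the reagent gives the diazomethylphosphonate anion that adds to the aldehyde and, after loss of phosphate and nitrogen, the alkylidene carbene rearranges to the terminal alkyne under conditions mild enough that the α-alkoxy stereocentre should not epimerise.

Step 5
Reactants: 10 tert-butyl{[(3S,4S)-3-(methoxymethoxy)non-1-yn-4-yl]oxy}dimethylsilane
Product: 11 (3S,4S)-3-(methoxymethoxy)non-1-yn-4-ol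
Conditions: TBAF, THF, 0 °C to rt
Reagents that add atoms: none
Why: Fluoride-induced desilylation frees the pentyl carbinol while the MOM ether and the alkyne are inert.

Step 6
Reactants: 12 5-hydroxy-2-methylbenzoic acid
Product: 14 5-[(tert-butyldimethylsilyl)oxy]-2-methylbenzoic acid, via bis-silylated acid 13 (not isolated)
Conditions: TBSCl (2.5 equiv), imidazole, DMF, rt; then AcOH–THF–H2O, rt
Reagents that add atoms: tert-butyldimethylsilyl chloride (TBSCl), CC(C)(C)[Si](C)(C)Cl
Why: Silylation of both acidic groups followed by selective hydrolysis of the far more labile silyl ester leaves the phenol masked and the acid free.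

Step 7
Reactants: 11 (3S,4S)-3-(methoxymethoxy)non-1-yn-4-ol; 14 5-[(tert-butyldimethylsilyl)oxy]-2-methylbenzoic acid
Product: 15 (3S,4S)-3-(methoxymethoxy)non-1-yn-4-yl 5-[(tert-butyldimethylsilyl)oxy]-2-methylbenzoate
Conditions: DCC, DMAP, CH2Cl2, 0 °C to rt
Reagents that add atoms: none
Why: Steglich esterification through the acylpyridinium ion acylates the only free hydroxyl with retention at C4, because its C–O bond is not broken.

Step 8
Reactants: 16 2-bromo-6-hydroxybenzaldehyde
Product: 17 3-bromo-2-(1,3-dioxolan-2-yl)phenol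
Conditions: ethylene glycol, p-TsOH (cat.), toluene, reflux, Dean–Stark
Reagents that add atoms: ethylene glycol, OCCO
Why: Acid-catalysed acetalisation driven by azeotropic removal of water converts the hindered aldehyde into the 1,3-dioxolane and leaves the phenol free.

Step 9
Reactants: 15 (3S,4S)-3-(methoxymethoxy)non-1-yn-4-yl 5-[(tert-butyldimethylsilyl)oxy]-2-methylbenzoate; 17 3-bromo-2-(1,3-dioxolan-2-yl)phenol
Product: 18 (3S,4S)-1-[2-(1,3-dioxolan-2-yl)-3-hydroxyphenyl]-3-(methoxymethoxy)non-1-yn-4-yl 5-[(tert-butyldimethylsilyl)oxy]-2-methylbenzoate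
Conditions: Pd(PhCN)2Cl2 (cat.), P(t-Bu)3 (cat.), CuI (cat.), i-Pr2NH, dioxane, rt to 50 °C
Reagents that add atoms: none
Why: Sonogashira coupling, in which zerovalent palladium carrying the bulky electron-rich phosphine inserts into the hindered C–Br bond, the copper acetylide of 15 transmetallates and reductive elimination forms the aryl–alkyne bond, while the phenol, aryl silyl ether, ester and acetals are inert to the amine base at this temperature.

Step 10
Reactants: 18 (3S,4S)-1-[2-(1,3-dioxolan-2-yl)-3-hydroxyphenyl]-3-(methoxymethoxy)non-1-yn-4-yl 5-[(tert-butyldimethylsilyl)oxy]-2-methylbenzoate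
Product: 19 (1Z,3S,4S)-1-[2-(1,3-dioxolan-2-yl)-3-hydroxyphenyl]-3-(methoxymethoxy)non-1-en-4-yl 5-[(tert-butyldimethylsilyl)oxy]-2-methylbenzoate
Conditions: H2 (1 atm), Lindlar catalyst (Pd on CaCO3, poisoned with Pb(OAc)2), quinoline, EtOAc, rt
Reagents that add atoms: none
Why: Lindlar semi-hydrogenation delivers H2 syn on the poisoned palladium surface to give the Z alkene, quinoline suppresses over-reduction, and no stereocentre is touched.

Step 11
Reactants: 19 (1Z,3S,4S)-1-[2-(1,3-dioxolan-2-yl)-3-hydroxyphenyl]-3-(methoxymethoxy)non-1-en-4-yl 5-[(tert-butyldimethylsilyl)oxy]-2-methylbenzoate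
Product: 20 (1Z,3S,4S)-1-[2-(1,3-dioxolan-2-yl)-3-hydroxyphenyl]-3-(methoxymethoxy)non-1-en-4-yl 5-hydroxy-2-methylbenzoate
Conditions: TBAF, AcOH, THF, 0 °C
Reagents that add atoms: none
Why: Fluoride cleaves the aryl silyl ether, and the acetic acid buffer keeps the medium from becoming basic enough to open the ester or move the acyl group.

Step 12
Reactants: 20 (1Z,3S,4S)-1-[2-(1,3-dioxolan-2-yl)-3-hydroxyphenyl]-3-(methoxymethoxy)non-1-en-4-yl 5-hydroxy-2-methylbenzoate
Product: 23 (S,S,Z)-configured 12-membered diaryl ether macrolactone (allylic O-MOM; aldehyde as 1,3-dioxolane; free ring B phenol), via ring B aryloxy(phenyl)iodine acetate 21 (not isolated), via macrocyclic 4-aryloxydienone 22 (not isolated)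
Conditions: PhI(OAc)2 (1.0 equiv, slow addition), NaHCO3, (CF3)2CHOH–CH2Cl2 (1:4), 1 mM, −20 °C
Reagents that add atoms: none
Why: Proposed new method: both phenols can exchange reversibly onto iodine, but only the ring B aryloxy(phenyl)iodine acetate 21 has an open para carbon, so loss of PhI and acetate gives a phenoxenium-like ring B with positive charge at C5, the ring A phenol oxygen bonds there, and the resulting 4-aryloxydienone 22, which carries H on the new ether carbon, tautomerises to phenol 23. The closest known reaction types are oxidative phenol couplings to diaryl ethers with trivalent iodine reagents or Tl(NO3)3, the para C–O coupling by which phenols are turned into poly(phenylene ether)s, and enzymatic diaryl ether formation, none of which has been shown as a para C–H/O–H macrocyclisation of two unhalogenated phenols. The 12-membered ring closes end to end by attack of the ring A oxygen on the ring B carbon next to the alkenyl-bearing carbon, leaving ring B ortho-bridged and ring A meta-bridged; no stereocentre is formed, and the two carbinol centres and the Z alkene are not involved. Four selectivities are required: ring B must be oxidised in preference to ring A, oxygen must attack in preference to carbon, at the para and not the ortho position, and the product must not be oxidised again. Because the aldehyde is masked as an acetal, ring B behaves as an electron-rich alkylphenol, whereas ring A is deactivated by its meta ester and its only carbon able to accept a nucleophile is the methyl-bearing, ester-flanked para carbon; attack at the free ortho carbon of ring B or by a ring A carbon would require a para-bridged or a 10-membered ring, and the Z alkene together with the s-trans ester already holds the two arenes close. High dilution, a buffered weakly nucleophilic fluoroalcohol medium and one equivalent of oxidant added slowly are meant to suppress oligomers, acetal loss and a second oxidation of the more electron-rich product.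

Step 13
Reactants: 23 (S,S,Z)-configured 12-membered diaryl ether macrolactone (allylic O-MOM; aldehyde as 1,3-dioxolane; free ring B phenol)
Product: 24 CNP0238900.1 (target)
Conditions: Me2BBr, CH2Cl2, −78 °C; then aq. NaHCO3–THF
Reagents that add atoms: water, O
Why: Bromoborane cleavage of acetals, in which Me2BBr coordinates an oxygen of the MOM group and of the dioxolane, bromide opens each to an α-bromo ether and a borinate that aqueous bicarbonate hydrolyses to the alcohol and the aldehyde, at a temperature where the lactone, the diaryl ether and the allylic C–O bond should stay intact.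

**Compound list**

1 | hexanal | CCCCCC=O | starting material
2 | 3-(methoxymethoxy)prop-1-ene | C=CCOCOC | starting material
3 | (Z)-3-(methoxymethoxy)allyllithium | [Li]C/C=C\OCOC | intermediate
4 | [(Z)-3-(methoxymethoxy)prop-2-en-1-yl]bis(isopinocampheyl)borane, isopinocampheyl groups from (−)-α-pinene | COCO/C=C\CB([C@H]1C[C@H]2C[C@@H]([C@@H]1C)C2(C)C)[C@H]1C[C@H]2C[C@@H]([C@@H]1C)C2(C)C | intermediate
5 | (3S,4S)-3-(methoxymethoxy)non-1-en-4-yl bis(isopinocampheyl)borinate | CCCCC[C@H](OB([C@H]1C[C@H]2C[C@@H]([C@@H]1C)C2(C)C)[C@H]1C[C@H]2C[C@@H]([C@@H]1C)C2(C)C)[C@@H](OCOC)C=C | intermediate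
6 | (3S,4S)-3-(methoxymethoxy)non-1-en-4-ol | CCCCC[C@H](O)[C@@H](OCOC)C=C | intermediate
7 | tert-butyl{[(3S,4S)-3-(methoxymethoxy)non-1-en-4-yl]oxy}dimethylsilane | CCCCC[C@H](O[Si](C)(C)C(C)(C)C)[C@@H](OCOC)C=C | intermediate
8 | secondary ozonide of 7, 3-[(1R,2S)-2-[(tert-butyldimethylsilyl)oxy]-1-(methoxymethoxy)heptyl]-1,2,4-trioxolane (trioxolane carbon undefined) | CCCCC[C@H](O[Si](C)(C)C(C)(C)C)[C@@H](OCOC)C1OCOO1 | intermediate
9 | (2R,3S)-3-[(tert-butyldimethylsilyl)oxy]-2-(methoxymethoxy)octanal | CCCCC[C@H](O[Si](C)(C)C(C)(C)C)[C@@H](OCOC)C=O | intermediate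
10 | tert-butyl{[(3S,4S)-3-(methoxymethoxy)non-1-yn-4-yl]oxy}dimethylsilane | CCCCC[C@H](O[Si](C)(C)C(C)(C)C)[C@@H](OCOC)C#C | intermediate
11 | (3S,4S)-3-(methoxymethoxy)non-1-yn-4-ol | CCCCC[C@H](O)[C@@H](OCOC)C#C | intermediate
12 | 5-hydroxy-2-methylbenzoic acid | Cc1ccc(O)cc1C(=O)O | starting material
13 | tert-butyldimethylsilyl 5-[(tert-butyldimethylsilyl)oxy]-2-methylbenzoate | Cc1ccc(O[Si](C)(C)C(C)(C)C)cc1C(=O)O[Si](C)(C)C(C)(C)C | intermediate
14 | 5-[(tert-butyldimethylsilyl)oxy]-2-methylbenzoic acid | Cc1ccc(O[Si](C)(C)C(C)(C)C)cc1C(=O)O | intermediate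
15 | (3S,4S)-3-(methoxymethoxy)non-1-yn-4-yl 5-[(tert-butyldimethylsilyl)oxy]-2-methylbenzoate | CCCCC[C@H](OC(=O)c1cc(O[Si](C)(C)C(C)(C)C)ccc1C)[C@@H](OCOC)C#C | intermediate
16 | 2-bromo-6-hydroxybenzaldehyde | O=Cc1c(O)cccc1Br | starting material
17 | 3-bromo-2-(1,3-dioxolan-2-yl)phenol | Oc1cccc(Br)c1C1OCCO1 | intermediate
18 | (3S,4S)-1-[2-(1,3-dioxolan-2-yl)-3-hydroxyphenyl]-3-(methoxymethoxy)non-1-yn-4-yl 5-[(tert-butyldimethylsilyl)oxy]-2-methylbenzoate | CCCCC[C@H](OC(=O)c1cc(O[Si](C)(C)C(C)(C)C)ccc1C)[C@@H](OCOC)C#Cc1cccc(O)c1C1OCCO1 | intermediate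
19 | (1Z,3S,4S)-1-[2-(1,3-dioxolan-2-yl)-3-hydroxyphenyl]-3-(methoxymethoxy)non-1-en-4-yl 5-[(tert-butyldimethylsilyl)oxy]-2-methylbenzoate | CCCCC[C@H](OC(=O)c1cc(O[Si](C)(C)C(C)(C)C)ccc1C)[C@@H](OCOC)/C=C\c1cccc(O)c1C1OCCO1 | intermediate
20 | (1Z,3S,4S)-1-[2-(1,3-dioxolan-2-yl)-3-hydroxyphenyl]-3-(methoxymethoxy)non-1-en-4-yl 5-hydroxy-2-methylbenzoate (open bis-phenol ester) | CCCCC[C@H](OC(=O)c1cc(O)ccc1C)[C@@H](OCOC)/C=C\c1cccc(O)c1C1OCCO1 | intermediate
21 | acetoxy(phenyl)iodine aryloxide formed at the ring B phenol of 20 (trivalent iodine) | CCCCC[C@H](OC(=O)c1cc(O)ccc1C)[C@@H](OCOC)/C=C\c1cccc(OI(OC(C)=O)c2ccccc2)c1C1OCCO1 | intermediate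
22 | macrocyclic 4-aryloxycyclohexa-2,5-dienone (ring B dearomatised, H on the new ether carbon, configuration there undefined) | CCCCC[C@@H]1OC(=O)c2cc(ccc2C)OC2C=CC(=O)C(C3OCCO3)=C2/C=C\[C@@H]1OCOC | intermediate
23 | (S,S,Z)-configured 12-membered diaryl ether macrolactone with allylic MOM ether, 1,3-dioxolane and free ring B phenol | CCCCC[C@@H]1OC(=O)c2cc(ccc2C)Oc2ccc(O)c(C3OCCO3)c2/C=C\[C@@H]1OCOC | intermediate
24 | CNP0238900.1 | CCCCC[C@@H]1OC(=O)c2cc(ccc2C)Oc2ccc(O)c(C=O)c2/C=C\[C@@H]1O | target

**Step count**

Total: 13 steps. Longest linear sequence: 11 steps (steps 1–5, 7, 9–13).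

**Steps most likely to fail**

Step 12 (proposed new method). Oxidation may start at ring A, a para-methylphenol that would be dearomatised at its methyl-bearing carbon. The product phenol, now a hydroquinone monoether, may be oxidised a second time, or intermolecular coupling may give oligomers. The fallback builds the diaryl ether first by known copper chemistry and closes the ring at the ester. It sets out from 16 (with 12 and 11) and comes back at 24. Aldehyde 16 would be iodinated para to the hydroxyl (NIS, cat. TsOH, MeCN) to 2-bromo-6-hydroxy-3-iodobenzaldehyde F1 and protected (MOMCl, i-Pr2NEt) as 2-bromo-3-iodo-6-(methoxymethoxy)benzaldehyde F2. Acid 12 would be esterified (MeOH, H2SO4) to methyl 5-hydroxy-2-methylbenzoate F3. Ullmann-type etherification of F3 at the iodide of F2 (CuI, picolinic acid, K3PO4, DMSO, 80 °C; iodide before bromide) should give methyl 5-[2-bromo-3-formyl-4-(methoxymethoxy)phenoxy]-2-methylbenzoate F4. Sonogashira coupling of its formyl-activated bromide with alkynol 11 (Pd(PPh3)2Cl2, CuI, Et3N) would give the aryl alkyne diaryl ether F5, and Lindlar reduction the Z alkene hydroxy ester F6. Saponification (LiOH, THF–H2O) gives the seco acid F7, and Yamaguchi macrolactonisation (2,4,6-trichlorobenzoyl chloride, Et3N; DMAP, toluene, high dilution) the bis-MOM macrolactone aldehyde F8. Me2BBr then removes both MOM groups to give 24.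

Step 9. Oxidative addition into the electron-rich bromide flanked by the dioxolane may be slow, so that alkyne homocoupling (Glaser) consumes 15. The fallback forms the Z alkene by a stereoretentive Suzuki–Miyaura coupling and also bypasses step 10. It sets out from 15 (with 17) and comes back at 19. Alkyne 15 would be iodinated (NIS, AgNO3, acetone) to the 1-iodoalkyne ester F9 and reduced with diimide (2-nitrobenzenesulfonyl hydrazide, Et3N) to the (Z)-1-iodoalkene ester F10. Bromide 17 would be converted by Miyaura borylation (bis(pinacolato)diboron, Pd(dppf)Cl2, KOAc, dioxane) into 2-(1,3-dioxolan-2-yl)-3-(pinacolboryl)phenol F11. Coupling of F10 with F11 (Pd(PPh3)4, K3PO4, THF–H2O, rt) should give 19.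

Step 13. One-pot Lewis acid unmasking may cause ionisation at the allylic carbon beside the styrene, incomplete ether cleavage or lactone opening. The fallback unmasks in two orthogonal stages. It sets out from 23 and comes back at 24. Transacetalisation (PPTS, acetone–H2O, 40 °C) would first free the aldehyde to give the MOM-protected macrocyclic aldehyde F12, whose electron-poor, hydrogen-bonded salicylaldehyde ring makes the allylic position less prone to ionise. The MOM ether would then be removed under non-protic conditions with TMSOTf and 2,2′-bipyridyl (CH2Cl2, 0 °C), followed by water.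

**Further compounds**

F1 | step 12 | 2-bromo-6-hydroxy-3-iodobenzaldehyde | O=Cc1c(O)ccc(I)c1Br
F2 | step 12 | 2-bromo-3-iodo-6-(methoxymethoxy)benzaldehyde | O=Cc1c(OCOC)ccc(I)c1Br
F3 | step 12 | methyl 5-hydroxy-2-methylbenzoate | COC(=O)c1cc(O)ccc1C
F4 | step 12 | methyl 5-[2-bromo-3-formyl-4-(methoxymethoxy)phenoxy]-2-methylbenzoate | COC(=O)c1cc(Oc2ccc(OCOC)c(C=O)c2Br)ccc1C
F5 | step 12 | methyl 5-{3-formyl-2-[(3S,4S)-4-hydroxy-3-(methoxymethoxy)non-1-yn-1-yl]-4-(methoxymethoxy)phenoxy}-2-methylbenzoate | COC(=O)c1cc(Oc2ccc(OCOC)c(C=O)c2C#C[C@H](OCOC)[C@@H](O)CCCCC)ccc1C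
F6 | step 12 | methyl 5-{3-formyl-2-[(1Z,3S,4S)-4-hydroxy-3-(methoxymethoxy)non-1-en-1-yl]-4-(methoxymethoxy)phenoxy}-2-methylbenzoate | COC(=O)c1cc(Oc2ccc(OCOC)c(C=O)c2/C=C\[C@H](OCOC)[C@@H](O)CCCCC)ccc1C
F7 | step 12 | 5-{3-formyl-2-[(1Z,3S,4S)-4-hydroxy-3-(methoxymethoxy)non-1-en-1-yl]-4-(methoxymethoxy)phenoxy}-2-methylbenzoic acid | OC(=O)c1cc(Oc2ccc(OCOC)c(C=O)c2/C=C\[C@H](OCOC)[C@@H](O)CCCCC)ccc1C
F8 | step 12 | (S,S,Z)-configured macrolactone aldehyde with MOM ethers on the ring B phenol and the allylic oxygen | CCCCC[C@@H]1OC(=O)c2cc(ccc2C)Oc2ccc(OCOC)c(C=O)c2/C=C\[C@@H]1OCOC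
F9 | step 9 | (3S,4S)-1-iodo-3-(methoxymethoxy)non-1-yn-4-yl 5-[(tert-butyldimethylsilyl)oxy]-2-methylbenzoate | CCCCC[C@H](OC(=O)c1cc(O[Si](C)(C)C(C)(C)C)ccc1C)[C@@H](OCOC)C#CI
F10 | step 9 | (1Z,3S,4S)-1-iodo-3-(methoxymethoxy)non-1-en-4-yl 5-[(tert-butyldimethylsilyl)oxy]-2-methylbenzoate | CCCCC[C@H](OC(=O)c1cc(O[Si](C)(C)C(C)(C)C)ccc1C)[C@@H](OCOC)/C=C\I
F11 | step 9 | 2-(1,3-dioxolan-2-yl)-3-(4,4,5,5-tetramethyl-1,3,2-dioxaborolan-2-yl)phenol | Oc1cccc(B2OC(C)(C)C(C)(C)O2)c1C1OCCO1
F12 | step 13 | (S,S,Z)-configured macrolactone aldehyde with free ring B phenol and allylic MOM ether | CCCCC[C@@H]1OC(=O)c2cc(ccc2C)Oc2ccc(O)c(C=O)c2/C=C\[C@@H]1OCOC
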